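The numbers in the tables are calculated with made-up constants; the scatter is artificial.

I decided to judge this flask by its late readings rather than by its early speed, and I wanted one number for them. The flask asked about is the delta run itself, continued.

common to all: Q 10 mM
- delta: E 20 mM; the very flask that is asked about, followed so far
- beta: E 40 mM; run made earlier
- flask: E 20.0 mM; time 8.0 h

- delta (time / h: J / %, Q / %): 0.667: 20.2, 72.1; 1.33: 18.0, 63.5; 2.50: 14.4, 56.9; 4.00: 10.8, 50.9; 8.00: 11.7, 47.6
- beta (time / h: J / %, Q / %): 1.50: 24.6, 56.9; 3.00: 18.5, 50.2; 5.00: 16.4, 42.5; 6.00: 16.2, 43.1; 8.00: 15.8, 40.6

(standard deviation of a reading: 1 percentage point)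

- violet: at 8.0 h take out 90% of the J then present, then wait 15 h
- amber: at 8.0 h add Q, 50.0% of the amount charged, then wait 15 h
- green: change nothing and wait 15 h more
- blue: at 8.0 h add E, 100% of the amount charged, then wait 15 h

- what is taken out of J is counted as made
- additions bring no volume worth counting

- J, in percent of the Q first charged, at 8.0 h
- which option adds most J ("none" when 2 percentage points or less is all one gets) (violet / amber / green / blue / none)
- J present, with what was taken out counted in, in percent of the Q first charged, after violet
- J present, with what was taken out counted in, in percent of the Q first charged, after green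

Beta looked nearly stopped: from 5.00 h to 8.00 h, J went from 16.4% to 15.8%. My first estimate was a plain balance, with J over Q proportional to E. Beta holds twice the E of delta, but the ratio went from 0.246 to 0.389, a factor of 1.58. That estimate failed.

So I supposed that J comes with a partner, and read beta at 8.00 h again: 0.0154. This is J squared over Q times the E charged, each in mM. I call it the stall number, an apparent equilibrium quotient. Delta at 8.00 h gives 0.0144, so it survived the change of E.

One objection remained. At 0.667 h delta gives 0.0283, twice as much, so the number is no constant of the run, and I used it for late readings and nothing earlier.

Beta's number with delta's Q gave me 12.1% of J now. Blue doubles E, and amber makes Q twice as much, so each gains about 5 percentage points. Violet, refilled to the same J, gains 11 points. But J's partner would stay behind, so that refill is a ceiling. Still, blue's gain is half of that, and I chose violet, which reckons more.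

The forecast gave 11.3% now, violet as best, 20.5% after violet and 11.5% after green, saying “this looks like equilibrium”. Its J is lower than mine.

The flask gave 10.9%, and violet won with 6.4 points, below my ceiling; blue gave 2.3 points and amber 1.1 points. After violet it held 17.3%, after green 9.64%.

    Q + E ⇌ J + Z (K = 0.0320, k = 0.700 L mol⁻¹ min⁻¹)
    Q ⇌ G (K = 0.680, k = 0.00300 min⁻¹)
    J ⇌ L (K = 1.70, k = 0.00300 min⁻¹)

With Q at 46.0%, the stall number gives this flask 11.9%, against the 10.9% it held. The neighbour flask charged with 4.0 mM of Q keeps the same E and has 38.9% of its Q left at 8.00 h. There the stall number gives 17.3% of J, and that flask held 16.2%.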